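**Strategy**

The methylidenecyclohexane ring (C1 bears the exocyclic CH2, C2 is CHCH3, C3 to C5 are CH2, C6 is quaternary) is cut into a C2–C1–C6 ketone and a C3–C4–C5 enal. Because C2 and C6 are both alpha to C1 and the opposite three carbons carry no substituent, ethyl 2-methyl-3-oxopentanoate and acrolein are joined in one flask: an enantioselective Michael addition makes C5–C6 and sets the quaternary centre, an aldol condensation makes C2–C3 and closes the ring as a cyclohexenone. The ester is then grown into the side chain, and the chromene is built by asymmetric allylic etherification and ring-closing metathesis.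

Key step: step 1

Remark: the enantiomer of each chiral catalyst or ligand that gives the drawn configuration is to be fixed in a trial run (both antipodes are available), and 4-methoxybenzene-1,2-diol is taken as a catalogue compound.

**Route**

Step 1
Reactants: 1 ethyl 2-methyl-3-oxopentanoate; 2 acrolein
Product: 4 ethyl (1S)-1,3-dimethyl-2-oxocyclohex-3-ene-1-carboxylate, via Michael adduct 3 (not isolated)
Conditions: 2 (2 equiv), 9-O-(9-phenanthryl)cupreidine or its cupreine pseudoenantiomer (10 mol %), CH2Cl2, −24 °C; then toluene, p-TsOH·H2O (20 mol %), 80 °C, same flask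
Reagents that add atoms: none
Why: The bifunctional cinchona base deprotonates the β-keto ester at C6 and hydrogen-bonds acrolein, so the enol adds through one face to the β-carbon (C5–C6, Michael addition); after the solvent switch the acid enolises the ketone toward C2, the only α-position that still carries hydrogen, the enol attacks the aldehyde carbon C3, and loss of water gives the conjugated enone. The closest known reaction type is the organocatalytic Michael/aldol-condensation [3+3] annulation of β-keto esters with enals. The six-membered ring closes by a 6-(enolendo)-exo-trig aldol addition. The only new stereocentre, quaternary C6, is set by the catalyst (ion pair with the quinuclidinium, hydrogen bond from the 6'-hydroxyl); C2 is still sp2 in 4. The step needs C-alkylation, a single Michael addition and enantioface control on an acyclic donor; the fully substituted donor carbon secures the first two and the internal hydrogen bond that fixes the enol geometry supports the third. Aldehyde self-condensation is the competing path and is held back by dilution in the acid stage.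

Step 2
Reactants: 4 ethyl (1S)-1,3-dimethyl-2-oxocyclohex-3-ene-1-carboxylate
Product: 5 ethyl (1S,3R)-1,3-dimethyl-2-oxocyclohexane-1-carboxylate
Conditions: H2 (50 bar), [Ir(cod)(L)]B[3,5-(CF3)2C6H3]4 (1 mol %, L = tBu-PHOX, enantiomer as required), CH2Cl2, rt
Reagents that add atoms: none
Why: Iridium-catalysed asymmetric hydrogenation of an α-substituted cyclic enone; the P,N ligand delivers H2 to the C2=C3 face anti to the pseudoaxial ester, which is also the less hindered face, so C2 becomes R with its methyl cis to the ester.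

Step 3
Reactants: 5 ethyl (1S,3R)-1,3-dimethyl-2-oxocyclohexane-1-carboxylate
Product: 6 ethyl (1S,3R)-1,3-dimethyl-2-methylidenecyclohexane-1-carboxylate
Conditions: Zn, CH2Br2, TiCl4, THF/CH2Cl2, 0 °C to rt
Reagents that add atoms: dibromomethane, BrCBr
Why: Takai–Lombardo methylenation is non-basic and works on hindered enolisable ketones, so the C2 centre should not epimerise and the ester is left alone.

Step 4
Reactants: 6 ethyl (1S,3R)-1,3-dimethyl-2-methylidenecyclohexane-1-carboxylate
Product: 7 [(1S,3R)-1,3-dimethyl-2-methylidenecyclohexyl]methanol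
Conditions: LiAlH4, Et2O, 0 °C
Reagents that add atoms: none
Why: Hydride reduction of the ester to the primary alcohol; the isolated alkene and both stereocentres are inert.

Step 5
Reactants: 7 [(1S,3R)-1,3-dimethyl-2-methylidenecyclohexyl]methanol
Product: 8 (1S,3R)-1,3-dimethyl-2-methylidenecyclohexane-1-carbaldehyde
Conditions: Pr4N[RuO4] (5 mol %), N-methylmorpholine N-oxide, 4 Å MS, CH2Cl2, rt
Reagents that add atoms: none
Why: Ley–Griffith oxidation stops at the aldehyde, which has no α-hydrogen and cannot epimerise or move into conjugation.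

Step 6
Reactants: 8 (1S,3R)-1,3-dimethyl-2-methylidenecyclohexane-1-carbaldehyde
Product: 9 (1R,3R)-1-ethenyl-1,3-dimethyl-2-methylidenecyclohexane
Conditions: Ph3PCH3Br, KOtBu, THF, 0 °C to rt; volatile product kept in pentane solution
Reagents that add atoms: methyltriphenylphosphonium bromide, C[P+](c1ccccc1)(c1ccccc1)c1ccccc1.[Br-]
Why: Wittig methylenation of a hindered, non-enolisable aldehyde.

Step 7
Reactants: 10 but-2-yn-1-ol
Product: 11 (2Z)-3-iodobut-2-en-1-ol
Conditions: NaAlH2(OCH2CH2OMe)2, Et2O, 0 °C to rt; then I2, THF, −78 °C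
Reagents that add atoms: iodine, II
Why: Alkoxide-directed trans-hydroalumination places aluminium at C3 cis to the CH2O group, and iodinolysis with retention gives the Z-iodide.

Step 8
Reactants: 9 (1R,3R)-1-ethenyl-1,3-dimethyl-2-methylidenecyclohexane; 11 (2Z)-3-iodobut-2-en-1-ol
Product: 13 (2Z)-5-[(1R,3R)-1,3-dimethyl-2-methylidenecyclohexyl]-3-methylpent-2-en-1-ol, via alkylborane 12 (not isolated)
Conditions: 9-BBN (1.0 equiv), THF, 0 °C to rt; then 11, Pd(dppf)Cl2 (5 mol %), AsPh3, aq. K3PO4, DMF, rt
Reagents that add atoms: none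
Why: Hydroboration/B-alkyl Suzuki–Miyaura coupling; 9-BBN should add anti-Markovnikov to the monosubstituted vinyl group in preference to the ring methylidene, which is shielded by a quaternary and a tertiary neighbour, and the alkenyl iodide couples with retention of the Z geometry.

Step 9
Reactants: 13 (2Z)-5-[(1R,3R)-1,3-dimethyl-2-methylidenecyclohexyl]-3-methylpent-2-en-1-ol
Product: 14 (2Z)-5-[(1R,3R)-1,3-dimethyl-2-methylidenecyclohexyl]-3-methylpent-2-en-1-yl methyl carbonate
Conditions: ClCO2Me, pyridine, CH2Cl2, 0 °C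
Reagents that add atoms: methyl chloroformate, COC(=O)Cl
Why: Acylation of the primary allylic alcohol gives the leaving group for the allylic substitution.

Step 10
Reactants: 15 4-methoxybenzene-1,2-diol
Product: 16 1,2-bis[(tert-butyldimethylsilyl)oxy]-4-methoxybenzene
Conditions: TBSCl (2.3 equiv), imidazole, DMF, rt
Reagents that add atoms: tert-butyldimethylsilyl chloride, CC(C)(C)[Si](C)(C)Cl
Why: Silylation of both phenols; fluoride removes these ethers at the end under near-neutral conditions.

Step 11
Reactants: 16 1,2-bis[(tert-butyldimethylsilyl)oxy]-4-methoxybenzene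
Product: 18 4,5-bis[(tert-butyldimethylsilyl)oxy]-2-methoxyphenol, via aryl boronate 17 (not isolated)
Conditions: B2pin2, [Ir(OMe)(cod)]2 (1.5 mol %), 4,4'-di-tert-butyl-2,2'-bipyridine, THF, 80 °C; then Oxone, acetone/H2O, rt
Reagents that add atoms: Oxone (potassium peroxymonosulfate), [K+].[O-]S(=O)(=O)OO
Why: Sterically controlled iridium-catalysed C–H borylation should take the C–H next to the small methoxy group (the others lie next to a bulky silyloxy group or between two substituents), and oxidation of the boronate gives the phenol.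

Step 12
Reactants: 18 4,5-bis[(tert-butyldimethylsilyl)oxy]-2-methoxyphenol
Product: 19 5,6-bis[(tert-butyldimethylsilyl)oxy]-2-hydroxy-3-methoxybenzaldehyde
Conditions: MgCl2, Et3N, paraformaldehyde, MeCN, reflux
Reagents that add atoms: paraformaldehyde (formaldehyde), C=O
Why: Magnesium-mediated ortho-formylation of phenols is specific for the ortho position, and only one is free.

Step 13
Reactants: 19 5,6-bis[(tert-butyldimethylsilyl)oxy]-2-hydroxy-3-methoxybenzaldehyde
Product: 20 3,4-bis[(tert-butyldimethylsilyl)oxy]-2-ethenyl-6-methoxyphenol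
Conditions: Ph3PCH3Br (2.5 equiv), KOtBu (2.5 equiv), THF, 0 °C to rt
Reagents that add atoms: methyltriphenylphosphonium bromide, C[P+](c1ccccc1)(c1ccccc1)c1ccccc1.[Br-]
Why: Wittig methylenation; the excess ylide covers the acidic phenol.

Step 14
Reactants: 14 (2Z)-5-[(1R,3R)-1,3-dimethyl-2-methylidenecyclohexyl]-3-methylpent-2-en-1-yl methyl carbonate; 20 3,4-bis[(tert-butyldimethylsilyl)oxy]-2-ethenyl-6-methoxyphenol
Product: 21 1-{[(3S)-5-[(1R,3R)-1,3-dimethyl-2-methylidenecyclohexyl]-3-methylpent-1-en-3-yl]oxy}-3,4-bis[(tert-butyldimethylsilyl)oxy]-2-ethenyl-6-methoxybenzene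
Conditions: Pd2(dba)3·CHCl3 (2.5 mol %), (R,R)- or (S,S)-N,N'-(cyclohexane-1,2-diyl)bis[2-(diphenylphosphino)benzamide] (7.5 mol %), CH2Cl2, rt
Reagents that add atoms: none
Why: Tsuji–Trost asymmetric allylic etherification; ionisation gives a 1,1-disubstituted π-allylpalladium complex that the phenoxide attacks at the more substituted terminus, and the chiral pocket of the ligand selects the face, setting the tertiary ether carbon as S from the geometrically pure Z-carbonate.

Step 15
Reactants: 21 1-{[(3S)-5-[(1R,3R)-1,3-dimethyl-2-methylidenecyclohexyl]-3-methylpent-1-en-3-yl]oxy}-3,4-bis[(tert-butyldimethylsilyl)oxy]-2-ethenyl-6-methoxybenzene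
Product: 22 (2S)-5,6-bis[(tert-butyldimethylsilyl)oxy]-2-{2-[(1R,3R)-1,3-dimethyl-2-methylidenecyclohexyl]ethyl}-8-methoxy-2-methyl-2H-chromene
Conditions: second-generation Grubbs catalyst (H2IMes)(PCy3)Cl2Ru=CHPh (5 mol %), CH2Cl2, 40 °C
Reagents that add atoms: none
Why: Ring-closing metathesis between the styrene and the allylic vinyl group closes the 2H-chromene without touching the ether stereocentre; the hindered 1,1-disubstituted ring alkene should not take part.

Step 16
Reactants: 22 (2S)-5,6-bis[(tert-butyldimethylsilyl)oxy]-2-{2-[(1R,3R)-1,3-dimethyl-2-methylidenecyclohexyl]ethyl}-8-methoxy-2-methyl-2H-chromene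
Product: 23 (2S)-2-{2-[(1R,3R)-1,3-dimethyl-2-methylidenecyclohexyl]ethyl}-8-methoxy-2-methyl-2H-chromene-5,6-diol
Conditions: Bu4NF (2.2 equiv), AcOH (2.5 equiv), THF, 0 °C, under argon
Reagents that add atoms: none
Why: Fluoride cleaves both aryl silyl ethers, and the acetic acid buffer keeps the electron-rich catechol protonated so that it, the chromene and the exocyclic alkene survive.

**Compound list**

1 | ethyl 2-methyl-3-oxopentanoate | CCC(=O)C(C)C(=O)OCC | starting material
2 | acrolein | C=CC=O | starting material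
3 | ethyl (2S)-2-methyl-3-oxo-2-(3-oxopropyl)pentanoate | O=CCC[C@](C(=O)CC)(C)C(=O)OCC | intermediate
4 | ethyl (1S)-1,3-dimethyl-2-oxocyclohex-3-ene-1-carboxylate | O=C1C(C)=CCC[C@]1(C)C(=O)OCC | intermediate
5 | ethyl (1S,3R)-1,3-dimethyl-2-oxocyclohexane-1-carboxylate | O=C1[C@H](C)CCC[C@]1(C)C(=O)OCC | intermediate
6 | ethyl (1S,3R)-1,3-dimethyl-2-methylidenecyclohexane-1-carboxylate | C=C1[C@H](C)CCC[C@]1(C)C(=O)OCC | intermediate
7 | [(1S,3R)-1,3-dimethyl-2-methylidenecyclohexyl]methanol | C=C1[C@H](C)CCC[C@]1(C)CO | intermediate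
8 | (1S,3R)-1,3-dimethyl-2-methylidenecyclohexane-1-carbaldehyde | C=C1[C@H](C)CCC[C@]1(C)C=O | intermediate
9 | (1R,3R)-1-ethenyl-1,3-dimethyl-2-methylidenecyclohexane | C=C1[C@H](C)CCC[C@]1(C)C=C | intermediate
10 | but-2-yn-1-ol | CC#CCO | starting material
11 | (2Z)-3-iodobut-2-en-1-ol | C/C(I)=C/CO | intermediate
12 | 9-{2-[(1S,3R)-1,3-dimethyl-2-methylidenecyclohexyl]ethyl}-9-borabicyclo[3.3.1]nonane | C=C1[C@H](C)CCC[C@]1(C)CCB1C2CCCC1CCC2 | intermediate
13 | (2Z)-5-[(1R,3R)-1,3-dimethyl-2-methylidenecyclohexyl]-3-methylpent-2-en-1-ol | C=C1[C@H](C)CCC[C@]1(C)CC/C(C)=C\CO | intermediate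
14 | (2Z)-5-[(1R,3R)-1,3-dimethyl-2-methylidenecyclohexyl]-3-methylpent-2-en-1-yl methyl carbonate | C=C1[C@H](C)CCC[C@]1(C)CC/C(C)=C\COC(=O)OC | intermediate
15 | 4-methoxybenzene-1,2-diol | COc1ccc(O)c(O)c1 | starting material
16 | 1,2-bis[(tert-butyldimethylsilyl)oxy]-4-methoxybenzene | COc1ccc(O[Si](C)(C)C(C)(C)C)c(O[Si](C)(C)C(C)(C)C)c1 | intermediate
17 | 2-{4,5-bis[(tert-butyldimethylsilyl)oxy]-2-methoxyphenyl}-4,4,5,5-tetramethyl-1,3,2-dioxaborolane | COc1cc(O[Si](C)(C)C(C)(C)C)c(O[Si](C)(C)C(C)(C)C)cc1B1OC(C)(C)C(C)(C)O1 | intermediate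
18 | 4,5-bis[(tert-butyldimethylsilyl)oxy]-2-methoxyphenol | COc1cc(O[Si](C)(C)C(C)(C)C)c(O[Si](C)(C)C(C)(C)C)cc1O | intermediate
19 | 5,6-bis[(tert-butyldimethylsilyl)oxy]-2-hydroxy-3-methoxybenzaldehyde | COc1cc(O[Si](C)(C)C(C)(C)C)c(O[Si](C)(C)C(C)(C)C)c(C=O)c1O | intermediate
20 | 3,4-bis[(tert-butyldimethylsilyl)oxy]-2-ethenyl-6-methoxyphenol | COc1cc(O[Si](C)(C)C(C)(C)C)c(O[Si](C)(C)C(C)(C)C)c(C=C)c1O | intermediate
21 | 1-{[(3S)-5-[(1R,3R)-1,3-dimethyl-2-methylidenecyclohexyl]-3-methylpent-1-en-3-yl]oxy}-3,4-bis[(tert-butyldimethylsilyl)oxy]-2-ethenyl-6-methoxybenzene | C=C1[C@H](C)CCC[C@]1(C)CC[C@@](Oc1c(OC)cc(O[Si](C)(C)C(C)(C)C)c(O[Si](C)(C)C(C)(C)C)c1C=C)(C)C=C | intermediate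
22 | (2S)-5,6-bis[(tert-butyldimethylsilyl)oxy]-2-{2-[(1R,3R)-1,3-dimethyl-2-methylidenecyclohexyl]ethyl}-8-methoxy-2-methyl-2H-chromene | C=C1[C@H](C)CCC[C@]1(C)CC[C@@]1(C)C=Cc2c(O[Si](C)(C)C(C)(C)C)c(O[Si](C)(C)C(C)(C)C)cc(OC)c2O1 | intermediate
23 | (2S)-2-{2-[(1R,3R)-1,3-dimethyl-2-methylidenecyclohexyl]ethyl}-8-methoxy-2-methyl-2H-chromene-5,6-diol | C=C1[C@H](C)CCC[C@]1(C)CC[C@@]1(C)C=Cc2c(O)c(O)cc(OC)c2O1 | target

**Count**

Total steps: 16. Longest linear sequence: 11 steps (steps 1, 2, 3, 4, 5, 6, 8, 9, 14, 15, 16).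

**Steps most likely to fail**

Step 14. The doubly ortho-substituted phenoxide may attack the unsubstituted allyl terminus and give the linear ether, the face selection may be incomplete, or the tertiary ether may re-ionise and scramble. The fallback gives up asymmetric induction at the chromene carbon and separates epimers instead. It sets out from 13: oxidation with MnO2 in CH2Cl2 gives (2Z)-5-[(1R,3R)-1,3-dimethyl-2-methylidenecyclohexyl]-3-methylpent-2-enal F1. Condensation of this enal with phenol 18 (ethylenediammonium diacetate, toluene, 110 °C) proceeds by ortho C-alkylation, dehydration to the ortho-quinone methide and oxa-6π electrocyclisation. It should give 22 together with its epimer at the chromene carbon, (2R)-5,6-bis[(tert-butyldimethylsilyl)oxy]-2-{2-[(1R,3R)-1,3-dimethyl-2-methylidenecyclohexyl]ethyl}-8-methoxy-2-methyl-2H-chromene F2. The two are separated by preparative HPLC and the route is rejoined at 22; compounds 19 to 21 are then not needed.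

Step 2. The catalyst and the substrate bias may be mismatched, giving poor facial selectivity at C2, and the new α-centre may epimerise by enolisation before the ketone is removed. The fallback uses hydroxyl-directed hydrogenation and sets out from 4. Reduction with NaBH4 and CeCl3·7H2O in MeOH at −78 °C gives ethyl (1S,2S)-2-hydroxy-1,3-dimethylcyclohex-3-ene-1-carboxylate F3; in the chelated form the ester is pseudoequatorial and hydride enters anti to the pseudoaxial methyl, so the hydroxyl is cis to that methyl. Hydrogenation with [Ir(cod)(PCy3)(py)]PF6 in CH2Cl2 delivers H2 to the face of the hydroxyl and gives ethyl (1S,2S,3R)-2-hydroxy-1,3-dimethylcyclohexane-1-carboxylate F4. Oxidation with Dess–Martin periodinane and NaHCO3 returns to the route at 5.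

Step 1. Enantioselectivity may erode because the enol geometry of an acyclic donor is not rigidly locked, and the aldehyde may oligomerise in the acid stage. The fallback keeps the one-flask annulation but drops the asymmetric catalyst. It sets out from 1 and 2: Et3N in CH2Cl2, then p-TsOH in toluene at 80 °C, gives 4 as the racemate, that is together with ethyl (1R)-1,3-dimethyl-2-oxocyclohex-3-ene-1-carboxylate F5. Preparative chromatography on a chiral stationary phase resolves the pair, and the route is rejoined at 4.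

**Further compounds**

F1 | step 14 | (2Z)-5-[(1R,3R)-1,3-dimethyl-2-methylidenecyclohexyl]-3-methylpent-2-enal | C=C1[C@H](C)CCC[C@]1(C)CC/C(C)=C\C=O
F2 | step 14 | (2R)-5,6-bis[(tert-butyldimethylsilyl)oxy]-2-{2-[(1R,3R)-1,3-dimethyl-2-methylidenecyclohexyl]ethyl}-8-methoxy-2-methyl-2H-chromene | C=C1[C@H](C)CCC[C@]1(C)CC[C@]1(C)C=Cc2c(O[Si](C)(C)C(C)(C)C)c(O[Si](C)(C)C(C)(C)C)cc(OC)c2O1
F3 | step 2 | ethyl (1S,2S)-2-hydroxy-1,3-dimethylcyclohex-3-ene-1-carboxylate | O[C@H]1C(C)=CCC[C@]1(C)C(=O)OCC
F4 | step 2 | ethyl (1S,2S,3R)-2-hydroxy-1,3-dimethylcyclohexane-1-carboxylate | O[C@H]1[C@H](C)CCC[C@]1(C)C(=O)OCC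
F5 | step 1 | ethyl (1R)-1,3-dimethyl-2-oxocyclohex-3-ene-1-carboxylate | O=C1C(C)=CCC[C@@]1(C)C(=O)OCC
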